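Read the flask at 40 min: the question then is how far its partner went, and what each reacted substrate cost in partner.

substrate 0.10 M; partner 0.130 M; time 40 min

    substrate + partner → single product + released group (k1 = 0.68 M⁻¹ s⁻¹)
    substrate + partner → other mono adduct + released group (k2 = 1.1 M⁻¹ s⁻¹)
    partner + single product → bis adduct + released group (k3 = 0.24 M⁻¹ s⁻¹)
    partner + other mono adduct → bis adduct + released group (k4 = 0.075 M⁻¹ s⁻¹)
    partner + released group ⇌ idle adduct, settled at all times (K5 = 6.0 M⁻¹)
    2 partner → homo dimer (k6 = 0.11 M⁻¹ s⁻¹)
    partner ⇌ dormant form (K7 = 21, k7 = 0.015 s⁻¹)

- part of the substrate that has reacted at 40 min
- share of free partner in free partner and idle adduct together, at 40 min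

- what is said of released group includes idle adduct
- a step written with two of one species runs at k times the square of its concentration and takes two of it each time
- run time (flask): 40 min

Compare two rate constants. Partner takes substrate at 1.78 M⁻¹ s⁻¹. It takes a mono adduct at 0.138 M⁻¹ s⁻¹, each adduct weighted by how often it forms. Their quotient 0.0775 is the second-take ratio, a selectivity factor. Both rates carry the same free partner, so divide them and time drops out. Integrate, counting the mono adducts as the part reacted. With r the substrate left and y the part reacted, as fractions of charge, bis adduct comes to w(−ln r − y), and partner taken per substrate charged is y plus that.

Now the budget. Homo dimer takes 12.9% of partner's starting traffic. I take that starting share as a high charge, since homo dimer's rate goes with the square of partner. Count dormant form as returned, which is a low charge: its return half-life of 16.2 min is shorter than the run, but 2.47 such half-lives still leave some of it out. I let the two errors offset, as a rough estimate. That leaves 1.13 per substrate. Try r = 3.88%: it costs 1.14, just above budget. So I expect about 96.1% reacted. Released group near 0.113 M then gives a free share of 59.5%.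

The forecast says 95% and 61%, holding that “the slow return from the dormant form over 40 min then drives conversion” upward.

The flask gives 96.0% and 60.0%, with 0.111 M of released group at 40.0 min. Put that conversion into the ratio: it charges 0.114 M of partner taken, slightly above the released group. At that time homo dimer holds 8.70% of the partner charged, less than my 12.9%, and dormant form holds 5.41%, where I charged none.

Take the neighbour flask with 0.033 M of partner. Its budget is 0.318, the ratio charges 0.502% for bis adduct, and so 31.3% should react. That flask gives 31.3%.

(The rate constants come from no measurement, and the outcome is calculated.)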